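**Plan**

- Retrosynthesis cuts three bonds in this order: the C=C of the 5-propenyl group (back to a C5 aldehyde), the O1–C2 ether bond of the dihydrofuran ring (back to an open 1,2-diarylpropan-1-ol), and the C3–C3a bond (back to a 5-bromovanillin-derived arylzinc and 2-bromo-3',4',5'-trimethoxypropiophenone).
- Enabling feature: C2 of the dihydrobenzofuran is a benzylic ether carbon carrying the 3,4,5-trimethoxyphenyl ring. Its 4-methoxy group stabilises a cation at C2, so O1 can re-form O1–C2 by capturing that cation next to the C3 methyl group.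
- Forward: the two purchased benzene rings are joined at C3–C3a by a Negishi coupling, the ketone is reduced, acid closes the dihydrofuran ring (the only ring made), and a Julia–Kocienski olefination completes the side chain.
- Stereochemistry: C3 (R) comes from the chiral nickel–pybox catalyst in the enantioconvergent coupling; C2 (R) is relayed from C3 by trans-selective ring closure; the E alkene comes from the olefination.

Key step: step 6

Assumption: the pybox enantiomer that delivers the (R)-ketone 8 is used in step 4; its sense of induction is taken from the parent coupling of 2-bromopropiophenones and would be confirmed on the first run.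
Assumption: sulfone 12 is treated as a catalogue reagent.

**Route**

Step 1
Reactants: 1 5-bromovanillin (3-bromo-4-hydroxy-5-methoxybenzaldehyde)
Product: 2 3-bromo-5-methoxy-4-(methoxymethoxy)benzaldehyde
Conditions: MOMCl (1.5 equiv), i-Pr2NEt (2 equiv), CH2Cl2, 0 °C → rt
Reagents that add atoms: chloromethyl methyl ether, COCCl
Why: Williamson-type O-alkylation of the acidic phenol should install a MOM ether that tolerates the later organomagnesium and organozinc chemistry and falls off in the acid step.

Step 2
Reactants: 2 3-bromo-5-methoxy-4-(methoxymethoxy)benzaldehyde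
Product: 3 1-bromo-5-(dimethoxymethyl)-3-methoxy-2-(methoxymethoxy)benzene
Conditions: HC(OMe)3 (3 equiv), MeOH, PPTS (5 mol%), rt; Et3N quench
Reagents that add atoms: trimethyl orthoformate, COC(OC)OC; methanol, CO
Why: Acid-catalysed acetalisation driven by the orthoformate as water scavenger should mask the aldehyde, PPTS at room temperature being too weak to cleave the aryl MOM ether; the product is handled on Et3N-deactivated silica.

Step 3
Reactants: 4 1-(3,4,5-trimethoxyphenyl)propan-1-one
Product: 5 rac-2-bromo-1-(3,4,5-trimethoxyphenyl)propan-1-one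
Conditions: CuBr2 (2.1 equiv), EtOAc–CHCl3, reflux
Reagents that add atoms: CuBr2, Br[Cu]Br
Why: α-Bromination of an aryl alkyl ketone through its enol with CuBr2 should spare the electron-rich ring, and a racemic bromide suffices because the next step is stereoconvergent.

Step 4
Reactants: 3 1-bromo-5-(dimethoxymethyl)-3-methoxy-2-(methoxymethoxy)benzene; 5 rac-2-bromo-1-(3,4,5-trimethoxyphenyl)propan-1-one
Product: 8 (R)-2-[5-(dimethoxymethyl)-3-methoxy-2-(methoxymethoxy)phenyl]-1-(3,4,5-trimethoxyphenyl)propan-1-one, via arylmagnesium bromide 6 (not isolated), via arylzinc iodide 7 (not isolated)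
Conditions: 3, Mg (I2-activated), THF, 40 °C; ZnI2, THF, rt; then 5 (limiting, 7 in 1.3 equiv), NiCl2(DME) (5 mol%), chiral pybox ligand (6.5 mol%), DME–THF, −30 °C; pH 7 buffer quench
Reagents that add atoms: none
Why: In this nickel-catalysed enantioconvergent Negishi α-arylation of a racemic secondary α-bromoketone, bromine abstraction gives a planar α-acyl radical, so both enantiomers of 5 funnel into one nickel–pybox intermediate that sets the (R) centre at C–C bond formation, and the near-neutral medium at −30 °C should keep the enolisable α-aryl ketone from racemising.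

Step 5
Reactants: 8 (R)-2-[5-(dimethoxymethyl)-3-methoxy-2-(methoxymethoxy)phenyl]-1-(3,4,5-trimethoxyphenyl)propan-1-one
Product: 9 (2R)-2-[5-(dimethoxymethyl)-3-methoxy-2-(methoxymethoxy)phenyl]-1-(3,4,5-trimethoxyphenyl)propan-1-ol (both epimers at C1)
Conditions: NaBH4, MeOH–THF, −20 → 0 °C
Reagents that add atoms: none
Why: Borohydride reduction of the aryl ketone should be faster at low temperature than enolisation, so the α-centre is kept, and the new carbinol centre (substrate-controlled, mixture accepted) needs no control because both epimers converge in step 6.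

Step 6
Reactants: 9 (2R)-2-[5-(dimethoxymethyl)-3-methoxy-2-(methoxymethoxy)phenyl]-1-(3,4,5-trimethoxyphenyl)propan-1-ol
Product: 11 (2R,3R)-7-methoxy-3-methyl-2-(3,4,5-trimethoxyphenyl)-2,3-dihydro-1-benzofuran-5-carbaldehyde, via free phenol aldehyde carbinol 10 (not isolated)
Conditions: CF3CO2H–CH2Cl2 (1:5), H2O (5 equiv), 0 °C → rt; sat. aq NaHCO3 quench
Reagents that add atoms: water, O
Why: Trifluoroacetic acid with a little water hydrolyses the dimethyl acetal, cleaves the MOM ether and protonates the benzylic hydroxyl, so that either carbinol epimer loses water to the same planar C2 cation, stabilised by the 4-methoxy group of the trimethoxyphenyl ring, and the phenol oxygen (free, or still MOM-capped with later loss of the methoxymethyl cation) traps it to form O1–C2. The closest known reaction type is the acid-mediated cyclodehydration of 1-aryl-2-(2-hydroxyaryl)propan-1-ols to trans-2-aryl-3-methyl-2,3-dihydrobenzofurans, an SN1 cycloetherification. The dihydrofuran ring closes in the 5-exo-trig mode, O1 adding to the cationic carbon whose charge is delocalised into the exocyclic aryl ring. The new C2 centre is controlled by the C3 centre set in step 4: in the cation the C3 methyl turns away from the aryl ring (allylic 1,3-strain), O1 adds to the face that leaves aryl and methyl anti, and any cis ether can re-ionise and drain to the more stable trans isomer, so that (3R) is relayed to (2R). The step needs trans selectivity and an intact C3 centre; the first is secured by the C3 methyl group as described, the second by the five-membered intramolecular capture, which at 0 °C to room temperature and short acid contact should outrun loss of the C3 proton or a 1,2-hydride shift.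

Step 7
Reactants: 11 (2R,3R)-7-methoxy-3-methyl-2-(3,4,5-trimethoxyphenyl)-2,3-dihydro-1-benzofuran-5-carbaldehyde; 12 5-(ethylsulfonyl)-1-phenyl-1H-tetrazole
Product: 14 (2R,3R)-7-methoxy-3-methyl-5-[(E)-prop-1-en-1-yl]-2-(3,4,5-trimethoxyphenyl)-2,3-dihydro-1-benzofuran, via potassium sulfonyl carbanion 13 (not isolated)
Conditions: 12, KN(SiMe3)2, DME, −60 °C; then 11, −60 °C → rt
Reagents that add atoms: none
Why: In this Julia–Kocienski olefination the metalated phenyltetrazolyl sulfone adds to the non-enolisable aldehyde, and Smiles rearrangement with loss of SO2 and tetrazololate should give the E alkene (anti adduct favoured with potassium in DME) without touching the C2 and C3 centres.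

**Compound list**

1 | 5-bromovanillin (3-bromo-4-hydroxy-5-methoxybenzaldehyde) | O=Cc1cc(Br)c(O)c(OC)c1 | starting material
2 | 3-bromo-5-methoxy-4-(methoxymethoxy)benzaldehyde | O=Cc1cc(Br)c(OCOC)c(OC)c1 | intermediate
3 | 1-bromo-5-(dimethoxymethyl)-3-methoxy-2-(methoxymethoxy)benzene | COC(OC)c1cc(Br)c(OCOC)c(OC)c1 | intermediate
4 | 1-(3,4,5-trimethoxyphenyl)propan-1-one | CCC(=O)c1cc(OC)c(OC)c(OC)c1 | starting material
5 | rac-2-bromo-1-(3,4,5-trimethoxyphenyl)propan-1-one | CC(Br)C(=O)c1cc(OC)c(OC)c(OC)c1 | intermediate
6 | [5-(dimethoxymethyl)-3-methoxy-2-(methoxymethoxy)phenyl]magnesium bromide (formed in the flask) | COC(OC)c1cc([Mg]Br)c(OCOC)c(OC)c1 | intermediate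
7 | [5-(dimethoxymethyl)-3-methoxy-2-(methoxymethoxy)phenyl]zinc iodide (formed in the flask) | COC(OC)c1cc([Zn]I)c(OCOC)c(OC)c1 | intermediate
8 | (R)-2-[5-(dimethoxymethyl)-3-methoxy-2-(methoxymethoxy)phenyl]-1-(3,4,5-trimethoxyphenyl)propan-1-one | COC(OC)c1cc(OC)c(OCOC)c(c1)[C@@H](C)C(=O)c1cc(OC)c(OC)c(OC)c1 | intermediate
9 | (2R)-2-[5-(dimethoxymethyl)-3-methoxy-2-(methoxymethoxy)phenyl]-1-(3,4,5-trimethoxyphenyl)propan-1-ol, both C1 epimers | COC(OC)c1cc(OC)c(OCOC)c(c1)[C@@H](C)C(O)c1cc(OC)c(OC)c(OC)c1 | intermediate
10 | 4-hydroxy-3-[(2R)-1-hydroxy-1-(3,4,5-trimethoxyphenyl)propan-2-yl]-5-methoxybenzaldehyde, both carbinol epimers (formed in the flask) | O=Cc1cc(OC)c(O)c(c1)[C@@H](C)C(O)c1cc(OC)c(OC)c(OC)c1 | intermediate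
11 | (2R,3R)-7-methoxy-3-methyl-2-(3,4,5-trimethoxyphenyl)-2,3-dihydro-1-benzofuran-5-carbaldehyde | O=Cc1cc(OC)c2c(c1)[C@@H](C)[C@H](c1cc(OC)c(OC)c(OC)c1)O2 | intermediate
12 | 5-(ethylsulfonyl)-1-phenyl-1H-tetrazole | CCS(=O)(=O)c1nnnn1-c1ccccc1 | starting material
13 | potassium 1-[(1-phenyl-1H-tetrazol-5-yl)sulfonyl]ethan-1-ide (formed in the flask) | C[CH-]S(=O)(=O)c1nnnn1-c1ccccc1.[K+] | intermediate
14 | (2R,3R)-7-methoxy-3-methyl-5-[(E)-prop-1-en-1-yl]-2-(3,4,5-trimethoxyphenyl)-2,3-dihydro-1-benzofuran | C/C=C/c1cc(OC)c2c(c1)[C@@H](C)[C@H](c1cc(OC)c(OC)c(OC)c1)O2 | target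

**Step count**

Total: 7 steps. Longest linear sequence: 6 steps (1 → 2 → 3 → 8 → 9 → 11 → 14, steps 1, 2, 4, 5, 6, 7).

**Steps most likely to fail**

Step 4. The methoxymethoxy group ortho to the zinc-bearing carbon may slow transmetalation and lower the enantioselectivity, and the α-aryl ketone may partly racemise by enolisation during coupling or work-up. The fallback takes the C3 centre from an epoxide by SN2 inversion instead of from a catalyst. It sets out from 3, which is converted into the Grignard reagent 6 as before. With CuI catalysis, 6 (in excess, the first equivalent serving as base) should open (2R,3R)-3-methyloxiranemethanol F1 at C3 with inversion; F1 comes from Sharpless epoxidation of (E)-but-2-en-1-ol with D-(−)-diisopropyl tartrate, Ti(OiPr)4 and t-BuOOH. The product would be (2S,3R)-3-[5-(dimethoxymethyl)-3-methoxy-2-(methoxymethoxy)phenyl]butane-1,2-diol F2; any 1,3-diol from attack at C2 is not cleaved in the next operation and is removed there. NaIO4 in buffered aqueous THF should cleave F2 to (R)-2-[5-(dimethoxymethyl)-3-methoxy-2-(methoxymethoxy)phenyl]propanal F3, which is used at once. Addition of 3,4,5-trimethoxyphenylmagnesium bromide F4 (from 5-bromo-1,2,3-trimethoxybenzene and Mg) at −78 °C gives both carbinol epimers and rejoins the route at 9.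

Step 6. Prolonged acid contact may erode the C3 configuration through loss of the C3 proton and re-protonation of the alkene, the trans selectivity may be incomplete, and formaldehyde released from the MOM group may alkylate the electron-rich rings. The fallback generates the same C2 cation under base-buffered conditions and uses the MOM ether oxygen as the internal nucleophile. It sets out from 9: Ms2O and Et3N in CH2Cl2 at −40 °C → rt should give the benzylic methanesulfonate F5, which ionises spontaneously. The MOM ether oxygen captures the cation and the resulting oxonium ion loses the methoxymethyl group (dealkylative cycloetherification by neighbouring-group participation), giving (2R,3R)-5-(dimethoxymethyl)-7-methoxy-3-methyl-2-(3,4,5-trimethoxyphenyl)-2,3-dihydro-1-benzofuran F6. Any alkene formed cannot be re-protonated in this medium, so the C3 centre of the cyclised material stays intact. PPTS in wet acetone at room temperature then frees the aldehyde and the route is rejoined at 11.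

Step 7. With an aromatic aldehyde the addition of the sulfonyl carbanion may be less anti-selective, giving incomplete E selectivity. The fallback forms the alkene without stereocontrol and then equilibrates it. It sets out from 11: ethyltriphenylphosphonium bromide and KN(SiMe3)2 in THF give ethylidenetriphenylphosphorane F7, whose Wittig reaction with 11 at −78 °C → rt should give mainly (2R,3R)-7-methoxy-3-methyl-5-[(Z)-prop-1-en-1-yl]-2-(3,4,5-trimethoxyphenyl)-2,3-dihydro-1-benzofuran F8. PdCl2(MeCN)2 (cat.) in CH2Cl2 at room temperature then isomerises the alkene to the thermodynamically preferred E isomer, rejoining the route at 14.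

**Further compounds**

F1 | step 4 | (2R,3R)-3-methyloxiranemethanol | C[C@H]1O[C@@H]1CO
F2 | step 4 | (2S,3R)-3-[5-(dimethoxymethyl)-3-methoxy-2-(methoxymethoxy)phenyl]butane-1,2-diol | COC(OC)c1cc(OC)c(OCOC)c(c1)[C@@H](C)[C@H](O)CO
F3 | step 4 | (R)-2-[5-(dimethoxymethyl)-3-methoxy-2-(methoxymethoxy)phenyl]propanal | COC(OC)c1cc(OC)c(OCOC)c(c1)[C@@H](C)C=O
F4 | step 4 | 3,4,5-trimethoxyphenylmagnesium bromide | COc1cc([Mg]Br)cc(OC)c1OC
F5 | step 6 | (2R)-2-[5-(dimethoxymethyl)-3-methoxy-2-(methoxymethoxy)phenyl]-1-(3,4,5-trimethoxyphenyl)propyl methanesulfonate, both C1 epimers | COC(OC)c1cc(OC)c(OCOC)c(c1)[C@@H](C)C(OS(C)(=O)=O)c1cc(OC)c(OC)c(OC)c1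
F6 | step 6 | (2R,3R)-5-(dimethoxymethyl)-7-methoxy-3-methyl-2-(3,4,5-trimethoxyphenyl)-2,3-dihydro-1-benzofuran | COC(OC)c1cc(OC)c2c(c1)[C@@H](C)[C@H](c1cc(OC)c(OC)c(OC)c1)O2
F7 | step 7 | ethylidenetriphenylphosphorane | CC=P(c1ccccc1)(c1ccccc1)c1ccccc1
F8 | step 7 | (2R,3R)-7-methoxy-3-methyl-5-[(Z)-prop-1-en-1-yl]-2-(3,4,5-trimethoxyphenyl)-2,3-dihydro-1-benzofuran | C/C=C\c1cc(OC)c2c(c1)[C@@H](C)[C@H](c1cc(OC)c(OC)c(OC)c1)O2
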